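## The problem

The target 24 is a stilbenoid built on a 2,3-dihydro-1-benzofuran. Ring A (the benzo ring, C3a to C7a) is fused to the dihydrofuran ring B (O1, C2, C3). Ring D (3,4-dihydroxyphenyl) sits on C2, ring C (3,5-dihydroxyphenyl) on C3, C6 carries a free hydroxyl, and C5 carries a trans-ethenyl bridge to ring E, a second resorcinol. The skeleton is five aryl units joined by few linking atoms, so the real tasks are the two adjacent stereocentres and the order in which the electron-rich rings are brought in. C2 and C3 are trans and both S. Trans is the more stable arrangement on ring B, so either centre can steer the other during a ring closure, but no resident stereocentre exists and the absolute sense must come from a reagent. The O1–C2 bond is a benzylic aryl ether whose carbon is para to an oxygen of ring D, so strong Lewis or Brønsted acids can ionise it. The E-stilbene rules out hydrogenolysis and long exposure to light, and the seven phenols, the catechol above all, are air-sensitive and must stay masked until the last step. The feature that opens a less obvious route is ring E: a 5-substituted resorcinol, oxygenated at alternate carbons and bound to C5 through CH=CH. That is the pattern a chain ArCH=CH–CO–CH2–CO–CH2–CO–CH3 gives after one C–C bond (methyl carbon to enone carbonyl carbon) and loss of water. Because C3–H is meta to the C5 side chain and C2–H is not activated, the protected core has no acidic hydrogen and should pass through the base that such a closure needs.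

## Retrosynthesis

**Target 24 to resorcinol 23.** The last operation frees the five phenols on rings A, C and D by cutting five O–CH2 bonds. Benzyl ethers are preferred to methyl ethers because they leave at low temperature under a Lewis acid with a cation trap, without hydrogen, whereas methyl ethers would need hot or prolonged Lewis-acid treatment that threatens O1–C2. In 23, ring E is already free, so only five ethers remain. The forward step must spare the alkene and ring B.

**Resorcinol 23 to trione 21 (key disconnection).** One ring bond of ring E is cut, between the carbon bearing the ethenyl group and its neighbouring CH, and both ring oxygens are returned to ketones. This gives the (E)-1-aryl-oct-1-ene-3,5,7-trione 21, with aldol adduct 22 on the way forward. The neighbouring cut, through the alkene, would need a preformed and protected ring E and a styrene-type coupling. The aldol cut draws ring E from a five-carbon commodity, delivers it unprotected, and leaves the alkene to a much easier acrylamide coupling. The forward reaction must give C-aldol closure in preference to O-closure and must not cleave the polyketone. The core must tolerate hydroxide.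

**Trione 21 to Weinreb amide 17 and pentane-2,4-dione 18.** The C3–C4 bond of the chain (acyl carbon to methylene) is cut. The 1,3-dianion 19 of 18 reacts at its terminal carbon. An N-methoxy-N-methylamide is preferred to an ester because the tetrahedral adduct 20 holds until quench, so the acidic trione is not released into the basic medium and a single acyl transfer is expected. The precursor 17 is a plain cinnamamide.

**Amide 17 to bromide 15 and acrylamide 16.** The aryl C5–vinyl bond is cut, a Mizoroki–Heck disconnection. An electron-poor acrylamide is the best class of alkene for this coupling, giving terminal attack and E geometry. Bromide 15 carries all three remaining rings and both stereocentres.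

**Bromide 15 to sulfone 11 and sulfonium salt 5.** C2–C3 and O1–C2 are cut together, a formal [4+1] annulation. Base unmasks the ortho-quinone methide 12 from 11 and the benzylide 13 from 5. Their adduct, betaine 14, closes ring B. This single step forms ring B and both stereocentres. The chiral C2-symmetric thiolane in 5 is asked to fix C2, and the trans closure then fixes C3. The cut is preferred to stepwise C–O and C–C constructions because rings C and D are already on their carbons before any stereocentre exists.

**Sulfone 11 to aldehyde 7 and aryl bromide 8.** The sulfonyl group is exchanged for hydroxyl (carbinol 10), and the carbinol carbon–ring C bond is cut. This is addition of Grignard reagent 9, made from 8, to salicylaldehyde 7. Aldehyde 7 comes from 5-bromo-2,4-dihydroxybenzaldehyde 6 by selective 4-O-benzylation. The bromine needed for the coupling at C5 is bought in place.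

**Salt 5 to thiolane 3 and benzylic chloride 4.** The S–CH2 bond is cut. Thiolane 3 comes from dimesylate 2 of commercial (2R,5R)-hexane-2,5-diol 1 by double displacement with inversion at both carbons.

## Roads not taken

**Alternative 1:** This cuts C2–ring D and C3–C3a in one three-component conjunctive coupling. The vinylboronate A2 (ring C on the β-carbon) is converted by the ring D aryllithium A3 into an ate complex. With the ring A bromide A4, Pd(OAc)2, a chiral ferrocenyl bisphosphine of the MandyPhos class and KOTf, ring D migrates from boron to the α-carbon while aryl-palladium delivers ring A to the β-carbon, giving boronate A1.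
- Merits: it is convergent, enantiocontrol is catalytic, and both centres are set at once from three simple pieces. In these respects it is better than the chosen plan, which uses a stoichiometric, though recoverable, chiral sulfide.
- Weak points: β-aryl alkenylboronates are the sluggish class for this reaction, and direct Suzuki–Miyaura coupling competes. The electrophile A4 is flanked by an ortho ether.
- After the coupling, the C–B bond of A1 still has to become O1–C2. Oxidation retains configuration, but the ring A phenol must then take the place of that oxygen with net retention. That means either a double inversion or an ionising closure in which C3 alone decides, so one catalyst-set centre is either at risk or redundant.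
- The ester of A1 then needs reduction and olefination to bring in ring E, and seven methyl ethers plus an acetal must be removed at the end.
- The chosen plan sets against this a closure in which C2, O1 and C3 are fixed in the same step, and a shorter path from the core to the stilbene.

**Alternative 2:** This cuts C3–C3a by an oxidative 1,2-shift. The (S)-flavanone A6 is treated with PhI(OAc)2 (a trivalent iodine oxidant) and H2SO4 in trimethyl orthoformate. Ring A migrates from the ketal carbon to the α-carbon, contracting the pyranone to the dihydrofuran ester A5.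
- Merits: flavanones are easy to make, the shift is stereospecific so C2 controls C3 and trans is reliable, and the mesylates on ring D suppress the competing shift of that ring. For trans control alone this is at least as good as an ylide annulation.
- Weak points: A5 carries an ester where ring C should be. Ring C must then be attached to a secondary benzylic carbon, for example by decarboxylative arylation through a C3 radical, which resets C3 and relies only on the trans preference.
- The C2 centre of A6 is labile to base by retro-oxa-Michael opening before the contraction.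
- Ring E is still missing, and mesylates and methyl ethers need different unmasking.
- The chosen plan places ring C before the stereocentres exist, so no aryl–C(sp3) bond has to be made on the finished ring B.

**Alternative 3:** This makes the same [4+1] cut as step 7 but in the methyl ether series, and it attaches ring E ready-made. Sulfone A8 and sulfonium salt A9 with Cs2CO3 give bromide A7. A Heck coupling with 3,5-dimethoxystyrene A10 gives the heptamethyl ether A11, and BBr3 finishes.
- Merits: after the core it needs two steps where the chosen plan needs four, and it handles no polyketone. On step count and robustness of ring E attachment it is the better route, and this is conceded.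
- Weak points: a Heck coupling of a hindered, electron-rich aryl bromide with an electron-rich styrene is slower and less regioselective than one with an acrylamide. Seven methyl ethers must be cleaved with BBr3 on a substrate whose O1–C2 bond is a para-alkoxybenzylic ether.
- The chosen plan sets against this a regiochemically clean coupling, a ring E that arrives unprotected from pentane-2,4-dione (so it can be varied or isotopically labelled), and a final unmasking of five benzyl ethers at low temperature.

Key step: step 10

Assumption: the benzylide from the (2S,5S)-thiolane is taken to react through the same face as in its known epoxidations, which predicts the (2S,3S) series; if the annulation gave the antipode, the (2R,5R)-thiolane from (2S,5S)-hexane-2,5-diol would be used unchanged in every other respect.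

Remark: trione 21 is drawn as the triketo tautomer although it should exist largely as enols.

## Route

Step 1
Reactants: 1 (2R,5R)-hexane-2,5-diol
Product: 2 (2R,5R)-hexane-2,5-diyl dimethanesulfonate
Conditions: MsCl, Et3N, CH2Cl2, 0 °C
Reagents that add atoms: methanesulfonyl chloride, CS(=O)(=O)Cl
Why: Standard O-sulfonylation of both secondary alcohols; the O–S bonds form without touching the carbon centres, so the (2R,5R) configuration is kept.

Step 2
Reactants: 2 (2R,5R)-hexane-2,5-diyl dimethanesulfonate
Product: 3 (2S,5S)-2,5-dimethylthiolane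
Conditions: Na2S·9H2O, EtOH, 20 → 40 °C; distillation
Reagents that add atoms: sodium sulfide, [Na+].[Na+].[S-2]
Why: Double SN2 displacement by sulfide (intermolecular, then 5-exo-tet) inverts both carbons, so the (2R,5R)-dimesylate should give the C2-symmetric trans-(2S,5S)-thiolane.

Step 3
Reactants: 3 (2S,5S)-2,5-dimethylthiolane; 4 4-(chloromethyl)-1,2-bis(benzyloxy)benzene
Product: 5 (2S,5S)-1-[3,4-bis(benzyloxy)benzyl]-2,5-dimethylthiolan-1-ium tetrafluoroborate
Conditions: AgBF4, acetone, 0 → 20 °C, dark
Reagents that add atoms: silver tetrafluoroborate, [Ag+].F[B-](F)(F)F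
Why: Silver-assisted S-alkylation of a dialkyl sulfide by a benzylic chloride; precipitation of AgCl and the non-nucleophilic counter-ion prevent reversal, and the C2 axis of 3 makes both sulfur lone pairs equivalent, so a single salt is expected.

Step 4
Reactants: 6 5-bromo-2,4-dihydroxybenzaldehyde
Product: 7 4-(benzyloxy)-5-bromo-2-hydroxybenzaldehyde
Conditions: BnBr, NaHCO3, KI (cat.), MeCN, 80 °C
Reagents that add atoms: benzyl bromide, BrCc1ccccc1
Why: Williamson etherification; the 4-OH (para to the formyl group, not hydrogen-bonded) is the more acidic phenol and is alkylated selectively by a weak base, while the chelated 2-OH stays free.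

Step 5
Reactants: 8 1,3-bis(benzyloxy)-5-bromobenzene; 7 4-(benzyloxy)-5-bromo-2-hydroxybenzaldehyde
Product: 10 5-(benzyloxy)-2-{[3,5-bis(benzyloxy)phenyl](hydroxy)methyl}-4-bromophenol (racemic), via 3,5-bis(benzyloxy)phenylmagnesium bromide 9 (not isolated)
Conditions: Mg, I2 (cat.), THF, 50 °C; then 7 (0.4 equiv), 0 → 20 °C; aq. NH4Cl
Reagents that add atoms: none
Why: Grignard formation and 1,2-addition to the aldehyde; the first equivalent of 9 is spent on the phenol, the chelated magnesium phenoxide then accepts the second, and the aryl bromide of 7 is inert to an aryl Grignard reagent at this temperature; the racemic carbinol centre is erased in step 7.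

Step 6
Reactants: 10 5-(benzyloxy)-2-{[3,5-bis(benzyloxy)phenyl](hydroxy)methyl}-4-bromophenol
Product: 11 5-(benzyloxy)-2-{[3,5-bis(benzyloxy)phenyl](4-methylbenzenesulfonyl)methyl}-4-bromophenol (racemic)
Conditions: p-TolSO2Na, p-TsOH·H2O, CH2Cl2, 20 °C
Reagents that add atoms: sodium 4-methylbenzenesulfinate, [Na+].Cc1ccc(cc1)S(=O)[O-]
Why: SN1-type substitution; acid ionises the benzhydrol, which is doubly activated by the ortho-hydroxyl and the para-benzyloxy group, and the sulfinate adds at sulfur to give a bench-stable precursor of the ortho-quinone methide.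

Step 7
Reactants: 11 5-(benzyloxy)-2-{[3,5-bis(benzyloxy)phenyl](4-methylbenzenesulfonyl)methyl}-4-bromophenol; 5 (2S,5S)-1-[3,4-bis(benzyloxy)benzyl]-2,5-dimethylthiolan-1-ium tetrafluoroborate
Product: 15 (2S,3S)-6-(benzyloxy)-2-[3,4-bis(benzyloxy)phenyl]-3-[3,5-bis(benzyloxy)phenyl]-5-bromo-2,3-dihydro-1-benzofuran, via ortho-quinone methide 12 (not isolated), via sulfonium benzylide 13 (not isolated), via phenoxide sulfonium betaine 14 (not isolated)
Conditions: Cs2CO3, CH2Cl2–MeCN, −20 → 0 °C
Reagents that add atoms: none
Why: Formal [4+1] annulation of a sulfonium ylide with an ortho-quinone methide; Cs2CO3 eliminates sulfinate from 11 to give 12 and deprotonates 5 to 13, conjugate addition of the ylide carbon to the exocyclic carbon of 12 forms C2–C3 and rearomatises ring A (betaine 14), and the phenoxide displaces the thiolane with inversion to form O1–C2. The C2-symmetric thiolane shields one face of the ylide carbon and so sets C2, and the anti arrangement needed for the displacement places the two aryl groups trans and so sets C3 relative to C2; the enantiomeric purity of 15 would be assayed on a chiral phase and raised by crystallisation if needed.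

Step 8
Reactants: 15 (2S,3S)-6-(benzyloxy)-2-[3,4-bis(benzyloxy)phenyl]-3-[3,5-bis(benzyloxy)phenyl]-5-bromo-2,3-dihydro-1-benzofuran; 16 N-methoxy-N-methylprop-2-enamide
Product: 17 (2E)-3-{(2S,3S)-6-(benzyloxy)-2-[3,4-bis(benzyloxy)phenyl]-3-[3,5-bis(benzyloxy)phenyl]-2,3-dihydro-1-benzofuran-5-yl}-N-methoxy-N-methylprop-2-enamide
Conditions: Pd(OAc)2 (5 mol %), P(o-tol)3, Et3N, DMF, 100 °C
Reagents that add atoms: none
Why: Mizoroki–Heck reaction; zerovalent palladium inserts into the aryl bromide, the electron-poor acrylamide inserts syn at its terminal carbon, and syn β-hydride elimination should give only the E-cinnamamide; the amine base is too weak to touch C2–H or C3–H.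

Step 9
Reactants: 17 (2E)-3-{(2S,3S)-6-(benzyloxy)-2-[3,4-bis(benzyloxy)phenyl]-3-[3,5-bis(benzyloxy)phenyl]-2,3-dihydro-1-benzofuran-5-yl}-N-methoxy-N-methylprop-2-enamide; 18 pentane-2,4-dione
Product: 21 (1E)-1-{(2S,3S)-6-(benzyloxy)-2-[3,4-bis(benzyloxy)phenyl]-3-[3,5-bis(benzyloxy)phenyl]-2,3-dihydro-1-benzofuran-5-yl}oct-1-ene-3,5,7-trione, via dilithium pentane-2,4-dionediide 19 (not isolated), via tetrahedral lithium adduct 20 (not isolated)
Conditions: 18 (2 equiv), LiN(i-Pr)2 (4 equiv), THF, −78 → 0 °C; then 17, −78 → −20 °C; aq. NH4Cl–AcOH, 0 °C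
Reagents that add atoms: none
Why: Acylation of a 1,3-diketone dianion at its terminal, more basic carbon by a Weinreb amide; the chelated adduct 20 survives until the buffered quench, so the acidic trione is not exposed to the dianion and one acyl transfer is expected, and the hard lithium enolate should add 1,2 to the donor-substituted cinnamamide. Strong acid is avoided in the work-up because it would close the trione to a 4-pyranone.

Step 10
Reactants: 21 (1E)-1-{(2S,3S)-6-(benzyloxy)-2-[3,4-bis(benzyloxy)phenyl]-3-[3,5-bis(benzyloxy)phenyl]-2,3-dihydro-1-benzofuran-5-yl}oct-1-ene-3,5,7-trione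
Product: 23 5-[(E)-2-{(2S,3S)-6-(benzyloxy)-2-[3,4-bis(benzyloxy)phenyl]-3-[3,5-bis(benzyloxy)phenyl]-2,3-dihydro-1-benzofuran-5-yl}ethenyl]benzene-1,3-diol, via aldol adduct 22 (not isolated)
Conditions: KOH (2 M aq.), THF–MeOH, Ar, dark, 20 → 45 °C; then aq. HCl to pH 4
Reagents that add atoms: none
Why: Hydroxide turns 21 into its polyenolate, in which a small equilibrium share is deprotonated at the terminal methyl carbon (C8 of the chain); this carbon adds to the enone carbonyl carbon C3 to give the tertiary aldolate 22, the only new C–C bond of the step. E1cB loss of hydroxide and enolisation of the two remaining ring ketones then give aromatic ring E with both hydroxyls free and the E-alkene unchanged. The closest known reaction type is the base-mediated aldol cyclisation and aromatisation of 2,4,6-triketones to 5-substituted resorcinols, the laboratory counterpart of the stilbene synthase closure. The ring closes in the 6-(enolendo)-exo-trig mode, which is favoured for enolates. No stereocentre is formed, since the carbinol carbon of 22 carries two identical ring arms and is lost on aromatisation, and C2 and C3 are untouched because neither C–H is acidic. The selectivity needed is C-aldol over O-closure and over chain cleavage: this is the only six-membered C-aldol the chain allows because its other terminus is the alkene carbon, O-closures to a 4-pyranone or a dihydropyranone are reversible in hydroxide whereas aromatisation is not, and the donor oxygens of ring A (O1 para and the C6 ether ortho to the side chain) make the β-carbon a poor acceptor for conjugate addition. Mild temperature and exclusion of oxygen should limit retro-Claisen cleavage and oxidation of the resorcinolate.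

Step 11
Reactants: 23 5-[(E)-2-{(2S,3S)-6-(benzyloxy)-2-[3,4-bis(benzyloxy)phenyl]-3-[3,5-bis(benzyloxy)phenyl]-2,3-dihydro-1-benzofuran-5-yl}ethenyl]benzene-1,3-diol
Product: 24 5-[(E)-2-{(2S,3S)-2-(3,4-dihydroxyphenyl)-3-(3,5-dihydroxyphenyl)-6-hydroxy-2,3-dihydro-1-benzofuran-5-yl}ethenyl]benzene-1,3-diol
Conditions: BCl3, C6HMe5, CH2Cl2, −78 °C, dark; MeOH quench
Reagents that add atoms: none
Why: Lewis-acid debenzylation with a cation scavenger; BCl3 activates the five primary benzyl ethers and pentamethylbenzene takes up the benzyl cations by Friedel–Crafts alkylation, so rings A and E and the stilbene should not be C-benzylated. At −78 °C the alkene is expected to survive, and O1–C2 is a hindered secondary position whose oxygen lone pair is delocalised into ring A, so both stereocentres should be kept.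

## Compound list

1 | (2R,5R)-hexane-2,5-diol | C[C@@H](O)CC[C@@H](C)O | starting material
2 | (2R,5R)-hexane-2,5-diyl dimethanesulfonate | C[C@@H](OS(C)(=O)=O)CC[C@@H](C)OS(C)(=O)=O | intermediate
3 | (2S,5S)-2,5-dimethylthiolane | C[C@H]1CC[C@H](C)S1 | intermediate
4 | 4-(chloromethyl)-1,2-bis(benzyloxy)benzene (3,4-bis(benzyloxy)benzyl chloride) | ClCc1ccc(OCc2ccccc2)c(OCc2ccccc2)c1 | starting material
5 | (2S,5S)-1-[3,4-bis(benzyloxy)benzyl]-2,5-dimethylthiolan-1-ium tetrafluoroborate | C[C@H]1CC[C@H](C)[S+]1Cc1ccc(OCc2ccccc2)c(OCc2ccccc2)c1.F[B-](F)(F)F | intermediate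
6 | 5-bromo-2,4-dihydroxybenzaldehyde | O=Cc1cc(Br)c(O)cc1O | starting material
7 | 4-(benzyloxy)-5-bromo-2-hydroxybenzaldehyde | O=Cc1cc(Br)c(OCc2ccccc2)cc1O | intermediate
8 | 1,3-bis(benzyloxy)-5-bromobenzene | Brc1cc(OCc2ccccc2)cc(OCc2ccccc2)c1 | starting material
9 | 3,5-bis(benzyloxy)phenylmagnesium bromide | Br[Mg]c1cc(OCc2ccccc2)cc(OCc2ccccc2)c1 | intermediate (not isolated)
10 | 5-(benzyloxy)-2-{[3,5-bis(benzyloxy)phenyl](hydroxy)methyl}-4-bromophenol, racemic | OC(c1cc(OCc2ccccc2)cc(OCc2ccccc2)c1)c1cc(Br)c(OCc2ccccc2)cc1O | intermediate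
11 | 5-(benzyloxy)-2-{[3,5-bis(benzyloxy)phenyl](4-methylbenzenesulfonyl)methyl}-4-bromophenol, racemic | Cc1ccc(cc1)S(=O)(=O)C(c1cc(OCc2ccccc2)cc(OCc2ccccc2)c1)c1cc(Br)c(OCc2ccccc2)cc1O | intermediate
12 | (6E)-3-(benzyloxy)-6-{[3,5-bis(benzyloxy)phenyl]methylidene}-4-bromocyclohexa-2,4-dien-1-one (ortho-quinone methide) | O=C1C=C(OCc2ccccc2)C(Br)=C/C1=C\c1cc(OCc2ccccc2)cc(OCc2ccccc2)c1 | intermediate (not isolated)
13 | [3,4-bis(benzyloxy)phenyl][(2S,5S)-2,5-dimethylthiolan-1-ium-1-yl]methanide (sulfonium benzylide) | C[C@H]1CC[C@H](C)[S+]1[CH-]c1ccc(OCc2ccccc2)c(OCc2ccccc2)c1 | intermediate (not isolated)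
14 | 5-(benzyloxy)-2-{(1S,2R)-2-[3,4-bis(benzyloxy)phenyl]-1-[3,5-bis(benzyloxy)phenyl]-2-[(2S,5S)-2,5-dimethylthiolan-1-ium-1-yl]ethyl}-4-bromophenolate (betaine) | [O-]c1cc(OCc2ccccc2)c(Br)cc1[C@H](c1cc(OCc2ccccc2)cc(OCc2ccccc2)c1)[C@H](c1ccc(OCc2ccccc2)c(OCc2ccccc2)c1)[S+]1[C@@H](C)CC[C@@H]1C | intermediate (not isolated)
15 | (2S,3S)-6-(benzyloxy)-2-[3,4-bis(benzyloxy)phenyl]-3-[3,5-bis(benzyloxy)phenyl]-5-bromo-2,3-dihydro-1-benzofuran | Brc1cc2c(cc1OCc1ccccc1)O[C@H](c1ccc(OCc3ccccc3)c(OCc3ccccc3)c1)[C@H]2c1cc(OCc3ccccc3)cc(OCc3ccccc3)c1 | intermediate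
16 | N-methoxy-N-methylprop-2-enamide | C=CC(=O)N(C)OC | starting material
17 | (2E)-3-{(2S,3S)-6-(benzyloxy)-2-[3,4-bis(benzyloxy)phenyl]-3-[3,5-bis(benzyloxy)phenyl]-2,3-dihydro-1-benzofuran-5-yl}-N-methoxy-N-methylprop-2-enamide | CON(C)C(=O)/C=C/c1cc2c(cc1OCc1ccccc1)O[C@H](c1ccc(OCc3ccccc3)c(OCc3ccccc3)c1)[C@H]2c1cc(OCc3ccccc3)cc(OCc3ccccc3)c1 | intermediate
18 | pentane-2,4-dione | CC(=O)CC(C)=O | starting material
19 | dilithium salt of the pentane-2,4-dione 1,3-dianion | [Li+].[Li+].C=C([O-])C=C(C)[O-] | intermediate (not isolated)
20 | dilithium salt of the tetrahedral adduct of 19 to the amide carbonyl of 17 (alkoxide and diketone enolate; both epimers at the new carbinolamine carbon) | [Li+].[Li+].CON(C)C([O-])(CC(=O)C=C(C)[O-])/C=C/c1cc2c(cc1OCc1ccccc1)O[C@H](c1ccc(OCc3ccccc3)c(OCc3ccccc3)c1)[C@H]2c1cc(OCc3ccccc3)cc(OCc3ccccc3)c1 | intermediate (not isolated)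
21 | (1E)-1-{(2S,3S)-6-(benzyloxy)-2-[3,4-bis(benzyloxy)phenyl]-3-[3,5-bis(benzyloxy)phenyl]-2,3-dihydro-1-benzofuran-5-yl}oct-1-ene-3,5,7-trione | CC(=O)CC(=O)CC(=O)/C=C/c1cc2c(cc1OCc1ccccc1)O[C@H](c1ccc(OCc3ccccc3)c(OCc3ccccc3)c1)[C@H]2c1cc(OCc3ccccc3)cc(OCc3ccccc3)c1 | intermediate (precursor of the key step)
22 | 5-[(E)-2-{(2S,3S)-6-(benzyloxy)-2-[3,4-bis(benzyloxy)phenyl]-3-[3,5-bis(benzyloxy)phenyl]-2,3-dihydro-1-benzofuran-5-yl}ethenyl]-5-hydroxycyclohexane-1,3-dione (aldol adduct) | O=C1CC(=O)CC(O)(C1)/C=C/c1cc2c(cc1OCc1ccccc1)O[C@H](c1ccc(OCc3ccccc3)c(OCc3ccccc3)c1)[C@H]2c1cc(OCc3ccccc3)cc(OCc3ccccc3)c1 | intermediate (not isolated)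
23 | 5-[(E)-2-{(2S,3S)-6-(benzyloxy)-2-[3,4-bis(benzyloxy)phenyl]-3-[3,5-bis(benzyloxy)phenyl]-2,3-dihydro-1-benzofuran-5-yl}ethenyl]benzene-1,3-diol | Oc1cc(O)cc(/C=C/c2cc3c(cc2OCc2ccccc2)O[C@H](c2ccc(OCc4ccccc4)c(OCc4ccccc4)c2)[C@H]3c2cc(OCc4ccccc4)cc(OCc4ccccc4)c2)c1 | intermediate (product of the key step)
24 | 5-[(E)-2-{(2S,3S)-2-(3,4-dihydroxyphenyl)-3-(3,5-dihydroxyphenyl)-6-hydroxy-2,3-dihydro-1-benzofuran-5-yl}ethenyl]benzene-1,3-diol | Oc1cc(O)cc(/C=C/c2cc3c(cc2O)O[C@H](c2ccc(O)c(O)c2)[C@H]3c2cc(O)cc(O)c2)c1 | target

## Step count and risks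

Total step count: 11. Longest linear sequence: 8 steps (steps 4 to 11 from 6; equally steps 1 to 3 and 7 to 11 from 1).

**Step 10 (key step).** The most likely failure is hydroxide-induced retro-Claisen cleavage of the polyketone chain outrunning the aldol. The chain sits mostly as an unreactive delocalised dianion, and the enone carbonyl is deactivated by the two donor oxygens of ring A. Reversible O-closure products may also build up, and the pentabenzyl substrate may dissolve poorly in the aqueous medium. Fallback: set out from bromide 15 and attach ring E ready-made. 1,3-Bis(benzyloxy)-5-ethenylbenzene F1 would be prepared from commercial 3,5-bis(benzyloxy)benzaldehyde by Wittig methylenation and coupled with 15 under Mizoroki–Heck conditions (Pd(OAc)2, P(t-Bu)3, a hindered amine). This would give (2S,3S)-6-(benzyloxy)-2-[3,4-bis(benzyloxy)phenyl]-3-[3,5-bis(benzyloxy)phenyl]-5-{(E)-2-[3,5-bis(benzyloxy)phenyl]ethenyl}-2,3-dihydro-1-benzofuran F2. The conditions of step 11, with more reagent for seven ethers, then return to the route at target 24. This gives up the biomimetic closure but uses only standard chemistry.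

**Step 7.** Chirality transfer may be incomplete. The ylide face may be discriminated poorly, or the electron-rich benzylic sulfonium centre of betaine 14 may ionise before ring closure, so that C2 is no longer set by inversion. The phenoxide of 11 may also be O-benzylated by salt 5, and quinone methide 12 may self-condense. Fallback: set out from sulfone 11 and run the annulation with the achiral salt 1-[3,4-bis(benzyloxy)benzyl]thiolan-1-ium tetrafluoroborate F3, made from thiolane and chloride 4 as in step 3. This would give racemic trans-6-(benzyloxy)-2-[3,4-bis(benzyloxy)phenyl]-3-[3,5-bis(benzyloxy)phenyl]-5-bromo-2,3-dihydro-1-benzofuran F4. Preparative chromatography on a chiral stationary phase would then resolve it, returning to the route at bromide 15.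

**Step 9.** The polyanionic product may aggregate and stall the acylation, conjugate addition may compete, and the trione may close to a pyranone or cleave during work-up. Fallback: set out from bromide 15 and replace the dianion with a neutral dienol ether.
- Heck coupling of 15 with acrylic acid would give (2E)-3-{(2S,3S)-6-(benzyloxy)-2-[3,4-bis(benzyloxy)phenyl]-3-[3,5-bis(benzyloxy)phenyl]-2,3-dihydro-1-benzofuran-5-yl}prop-2-enoic acid F5.
- Oxalyl chloride with catalytic DMF would give the acid chloride (2E)-3-{(2S,3S)-6-(benzyloxy)-2-[3,4-bis(benzyloxy)phenyl]-3-[3,5-bis(benzyloxy)phenyl]-2,3-dihydro-1-benzofuran-5-yl}prop-2-enoyl chloride F6.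
- C-acylation of (3Z)-2,4-bis(trimethylsilyloxy)penta-1,3-diene F7 (from 18 by double silylation) at its terminal carbon by F6 in CH2Cl2 at −78 °C, followed by aqueous work-up, would return to the route at trione 21.

**Step 11.** The Lewis acid may ionise the O1–C2 bond, leading to ring opening, trapping of the benzylic cation or epimerisation at C2. Ring E may be C-benzylated if the scavenger is outcompeted. Fallback: set out from 23 and give up the Lewis acid altogether. The benzyl ethers would be cleaved by SN2 attack of a thiolate at the benzylic CH2 (NaSEt, DMF, 100 °C, argon), followed by acidification, returning to the route at target 24. No new compound is involved.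

## Further compounds

F1 | step 10 | 1,3-bis(benzyloxy)-5-ethenylbenzene | C=Cc1cc(OCc2ccccc2)cc(OCc2ccccc2)c1
F2 | step 10 | (2S,3S)-6-(benzyloxy)-2-[3,4-bis(benzyloxy)phenyl]-3-[3,5-bis(benzyloxy)phenyl]-5-{(E)-2-[3,5-bis(benzyloxy)phenyl]ethenyl}-2,3-dihydro-1-benzofuran | C(c1ccccc1)Oc1cc(OCc2ccccc2)cc(/C=C/c2cc3c(cc2OCc2ccccc2)O[C@H](c2ccc(OCc4ccccc4)c(OCc4ccccc4)c2)[C@H]3c2cc(OCc4ccccc4)cc(OCc4ccccc4)c2)c1
F3 | step 7 | 1-[3,4-bis(benzyloxy)benzyl]thiolan-1-ium tetrafluoroborate | C1CC[S+](C1)Cc1ccc(OCc2ccccc2)c(OCc2ccccc2)c1.F[B-](F)(F)F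
F4 | step 7 | racemic trans-6-(benzyloxy)-2-[3,4-bis(benzyloxy)phenyl]-3-[3,5-bis(benzyloxy)phenyl]-5-bromo-2,3-dihydro-1-benzofuran (both enantiomers) | Brc1cc2c(cc1OCc1ccccc1)O[C@H](c1ccc(OCc3ccccc3)c(OCc3ccccc3)c1)[C@H]2c1cc(OCc3ccccc3)cc(OCc3ccccc3)c1.Brc1cc2c(cc1OCc1ccccc1)O[C@@H](c1ccc(OCc3ccccc3)c(OCc3ccccc3)c1)[C@@H]2c1cc(OCc3ccccc3)cc(OCc3ccccc3)c1
F5 | step 9 | (2E)-3-{(2S,3S)-6-(benzyloxy)-2-[3,4-bis(benzyloxy)phenyl]-3-[3,5-bis(benzyloxy)phenyl]-2,3-dihydro-1-benzofuran-5-yl}prop-2-enoic acid | OC(=O)/C=C/c1cc2c(cc1OCc1ccccc1)O[C@H](c1ccc(OCc3ccccc3)c(OCc3ccccc3)c1)[C@H]2c1cc(OCc3ccccc3)cc(OCc3ccccc3)c1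
F6 | step 9 | (2E)-3-{(2S,3S)-6-(benzyloxy)-2-[3,4-bis(benzyloxy)phenyl]-3-[3,5-bis(benzyloxy)phenyl]-2,3-dihydro-1-benzofuran-5-yl}prop-2-enoyl chloride | ClC(=O)/C=C/c1cc2c(cc1OCc1ccccc1)O[C@H](c1ccc(OCc3ccccc3)c(OCc3ccccc3)c1)[C@H]2c1cc(OCc3ccccc3)cc(OCc3ccccc3)c1
F7 | step 9 | (3Z)-2,4-bis(trimethylsilyloxy)penta-1,3-diene | C=C(O[Si](C)(C)C)/C=C(/C)O[Si](C)(C)C
F0 | step 11 | none | none
A1 | alternative 1 | methyl 5-[(1S,2S)-2-(3,4-dimethoxyphenyl)-1-(3,5-dimethoxyphenyl)-2-(4,4,5,5-tetramethyl-1,3,2-dioxaborolan-2-yl)ethyl]-2-methoxy-4-(methoxymethoxy)benzoate | CC1(C)OB(OC1(C)C)[C@H](c1ccc(OC)c(OC)c1)[C@H](c1cc(C(=O)OC)c(OC)cc1OCOC)c1cc(OC)cc(OC)c1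
A2 | alternative 1 | 2-[(E)-2-(3,5-dimethoxyphenyl)ethenyl]-4,4,5,5-tetramethyl-1,3,2-dioxaborolane | COc1cc(/C=C/B2OC(C)(C)C(C)(C)O2)cc(OC)c1
A3 | alternative 1 | (3,4-dimethoxyphenyl)lithium | [Li]c1ccc(OC)c(OC)c1
A4 | alternative 1 | methyl 5-bromo-2-methoxy-4-(methoxymethoxy)benzoate | COC(=O)c1cc(Br)c(OCOC)cc1OC
A5 | alternative 2 | methyl (2S,3S)-5-bromo-6-methoxy-2-[3,4-bis(methylsulfonyloxy)phenyl]-2,3-dihydro-1-benzofuran-3-carboxylate | Brc1cc2c(cc1OC)O[C@H](c1ccc(OS(C)(=O)=O)c(OS(C)(=O)=O)c1)[C@H]2C(=O)OC
A6 | alternative 2 | (2S)-6-bromo-7-methoxy-2-[3,4-bis(methylsulfonyloxy)phenyl]-2,3-dihydro-4H-chromen-4-one | O=C1C[C@@H](c2ccc(OS(C)(=O)=O)c(OS(C)(=O)=O)c2)Oc2cc(OC)c(Br)cc12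
A7 | alternative 3 | (2S,3S)-5-bromo-2-(3,4-dimethoxyphenyl)-3-(3,5-dimethoxyphenyl)-6-methoxy-2,3-dihydro-1-benzofuran | Brc1cc2c(cc1OC)O[C@H](c1ccc(OC)c(OC)c1)[C@H]2c1cc(OC)cc(OC)c1
A8 | alternative 3 | 4-bromo-2-[(3,5-dimethoxyphenyl)(4-methylbenzenesulfonyl)methyl]-5-methoxyphenol | Cc1ccc(cc1)S(=O)(=O)C(c1cc(OC)cc(OC)c1)c1cc(Br)c(OC)cc1O
A9 | alternative 3 | (2S,5S)-1-(3,4-dimethoxybenzyl)-2,5-dimethylthiolan-1-ium tetrafluoroborate | C[C@H]1CC[C@H](C)[S+]1Cc1ccc(OC)c(OC)c1.F[B-](F)(F)F
A10 | alternative 3 | 1-ethenyl-3,5-dimethoxybenzene | C=Cc1cc(OC)cc(OC)c1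
A11 | alternative 3 | (2S,3S)-2-(3,4-dimethoxyphenyl)-3-(3,5-dimethoxyphenyl)-5-[(E)-2-(3,5-dimethoxyphenyl)ethenyl]-6-methoxy-2,3-dihydro-1-benzofuran | COc1cc(OC)cc(/C=C/c2cc3c(cc2OC)O[C@H](c2ccc(OC)c(OC)c2)[C@H]3c2cc(OC)cc(OC)c2)c1
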